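**Retrosynthetic overview**

- The plan rests on the ester-bearing ring of the naphthoate (ring A: C1–C4, C4a, C8a). The aryl ether oxygen on C4 and the prenyl CH2 on C3 are neighbours and sit next to the C2 ester, so the C4–O and C3–CH2 bonds are cut together. This leads back to a C3–C4 naphthalyne, a masked 2-naphthol and prenyl bromide.
- The aryne is released from an ortho-silyl aryl triflate, made from methyl 1,4-dihydroxy-2-naphthoate by C3 bromination, bis-O-silylation, bromine–lithium exchange with retro-Brook shift and triflation, then O1 methoxymethylation.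
- The naphthol comes from naphthalene-1,4-diol by bis-methoxymethylation and ortho-lithiation/borylation/oxidation. The quinone stays masked as its bis(methoxymethyl) hydroquinone ether until the last two steps (HCl/MeOH, then Ag2O).
- No ring is formed anywhere in the route; both naphthalene units are bought intact.

Key step: step 7

Remark on the chemistry: the target has no stereocentre and its trisubstituted prenyl alkene has no E/Z isomers, so no stereocontrol is needed. Naphthalene-1,4-diol and methyl 1,4-dihydroxy-2-naphthoate are taken as commercial.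

**Route**

Step 1
Reactants: 1 methyl 1,4-dihydroxy-2-naphthoate
Product: 2 methyl 3-bromo-1,4-dihydroxy-2-naphthoate
Conditions: Br2 (1.0 equiv), AcOH/CH2Cl2, 0 °C → rt; aq. Na2S2O4 wash
Reagents that add atoms: bromine, BrBr
Why: Electrophilic aromatic bromination at C3, the only open position of ring A and ortho to the free 4-OH; one equivalent of Br2 should end at the same bromohydroquinone whether it substitutes directly or oxidises to the quinone that then adds HBr at C3, and the dithionite wash returns any residual quinone to the hydroquinone level.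

Step 2
Reactants: 2 methyl 3-bromo-1,4-dihydroxy-2-naphthoate
Product: 3 methyl 3-bromo-1,4-bis(trimethylsilyloxy)-2-naphthoate
Conditions: HMDS (neat), cat. (NH4)2SO4, 90 °C; evaporate, use crude
Reagents that add atoms: hexamethyldisilazane, C[Si](C)(C)N[Si](C)(C)C
Why: O-silylation of both phenols with HMDS under forcing conditions (ammonia is the only by-product) should cover the ester-chelated 1-OH as well, so the moisture-sensitive bis(silyl ether) can go straight into the lithiation.

Step 3
Reactants: 3 methyl 3-bromo-1,4-bis(trimethylsilyloxy)-2-naphthoate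
Product: 7 methyl 1-hydroxy-4-(trifluoromethylsulfonyloxy)-3-(trimethylsilyl)-2-naphthoate, via C3 aryllithium 4 (not isolated), via lithium naphtholate 5 (not isolated), via O1-silyl aryl triflate 6 (not isolated)
Conditions: n-BuLi (1.05 equiv), THF, −100 → −78 °C; Tf2O (1.2 equiv), −78 → 0 °C; then 1 M aq. HCl, THF, 0 °C → rt
Reagents that add atoms: trifluoromethanesulfonic anhydride, O=S(=O)(OS(=O)(=O)C(F)(F)F)C(F)(F)F
Why: Bromine–lithium exchange, retro-Brook 1,3-shift of silicon from O4 to C3 and O-triflation of the resulting naphtholate is the standard entry to ortho-silyl aryl triflates; exchange at −100 °C should outrun addition to the doubly ortho-flanked methyl ester because the aryllithium is quenched intramolecularly as it forms, and dilute acid then hydrolyses only the O1–Si ether, the C3–Si bond on the electron-poor ring being stable.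

Step 4
Reactants: 7 methyl 1-hydroxy-4-(trifluoromethylsulfonyloxy)-3-(trimethylsilyl)-2-naphthoate
Product: 8 methyl 1-(methoxymethoxy)-4-(trifluoromethylsulfonyloxy)-3-(trimethylsilyl)-2-naphthoate
Conditions: MOMCl, i-Pr2NEt, cat. n-Bu4NI, CH2Cl2, 0 → 40 °C
Reagents that add atoms: chloromethyl methyl ether, COCCl
Why: O-alkylation of the chelated 1-naphthol to its methoxymethyl ether with an amine base; no fluoride or strong oxyanion is present, so the silyl triflate should be untouched.

Step 5
Reactants: 9 naphthalene-1,4-diol
Product: 10 1,4-bis(methoxymethoxy)naphthalene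
Conditions: NaH, MOMCl, DMF, 0 °C → rt, under argon
Reagents that add atoms: chloromethyl methyl ether, COCCl
Why: Williamson-type O-alkylation of both phenoxides (argon, because the dianion is air-sensitive) gives the bis(methoxymethyl) ether that masks the quinone against organolithium and copper reagents.

Step 6
Reactants: 10 1,4-bis(methoxymethoxy)naphthalene
Product: 13 1,4-bis(methoxymethoxy)naphthalen-2-ol, via C2 aryllithium 11 (not isolated), via lithium aryltrimethoxyborate 12 (not isolated)
Conditions: n-BuLi, TMEDA, THF, 0 °C; B(OMe)3, −78 °C → rt; 30% H2O2, aq. NaOH, 0 °C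
Reagents that add atoms: hydrogen peroxide, OO
Why: Directed ortho-metalation by the methoxymethoxy group (C2 and C3 are equivalent by symmetry), borylation and oxidative conversion of C–B into C–O should deliver the 2-naphthol.

Step 7
Reactants: 8 methyl 1-(methoxymethoxy)-4-(trifluoromethylsulfonyloxy)-3-(trimethylsilyl)-2-naphthoate; 13 1,4-bis(methoxymethoxy)naphthalen-2-ol; 14 prenyl bromide (1-bromo-3-methylbut-2-ene)
Product: 18 methyl 4-{[1,4-bis(methoxymethoxy)naphthalen-2-yl]oxy}-1-(methoxymethoxy)-3-(3-methylbut-2-enyl)-2-naphthoate, via copper aryloxide 15 (not isolated), via 3,4-naphthalyne 16 (not isolated), via C3 arylcopper 17 (not isolated)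
Conditions: 13 (1.2 equiv), CuMes (mesitylcopper, monovalent copper, 1.2 equiv), THF, rt; CsF (3 equiv), 18-crown-6 (3 equiv), slow addition of 8 (1.0 equiv), THF, 0 °C → rt; then 14 (3 equiv), 0 °C → rt
Reagents that add atoms: none
Why: Proposed new method: fluoride removes the C3 silyl group, triflate leaves from C4, and the resulting naphthalyne 16 is taken up by copper aryloxide 15 with oxygen bonding to C4 and copper to C3, giving arylcopper 17, which prenyl bromide then alkylates. The closest known reaction types are the addition of phenoxides to arynes to give diaryl ethers and the copper-mediated 1,2-difunctionalisation of arynes that ends with an allyl halide. No ring is closed and no stereocentre is formed. The step needs oxygen at C4 and carbon at C3: the C2 ester withdraws inductively and so places the developing negative charge on the adjacent C3, where its carbonyl oxygen can also chelate copper, and it screens C3 sterically, which together should override the usual preference of a 1,2-naphthalyne for attack at the carbon remote from the peri hydrogen. O-arylation rather than C-arylation of the naphtholate is expected because its nucleophilic C1 carries a methoxymethoxy group, and because CuMes leaves only mesitylene, no proton source remains to quench 17. Prenyl bromide is held back until 8 is consumed so that it cannot O-alkylate 15, and the hindered arylcopper should attack the unhindered CH2 terminus (SN2) in preference to the tertiary one (SN2′).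

Step 8
Reactants: 18 methyl 4-{[1,4-bis(methoxymethoxy)naphthalen-2-yl]oxy}-1-(methoxymethoxy)-3-(3-methylbut-2-enyl)-2-naphthoate
Product: 19 methyl 4-[(1,4-dihydroxynaphthalen-2-yl)oxy]-1-hydroxy-3-(3-methylbut-2-enyl)-2-naphthoate
Conditions: HCl (1.25 M in MeOH), MeOH/THF, degassed, rt → 40 °C
Reagents that add atoms: none
Why: Acid-catalysed acetal exchange with methanol should cleave all three aryl methoxymethyl ethers (the one beside the ester fastest), while dilute acid near room temperature leaves the prenyl alkene, the methyl ester and the diaryl ether alone.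

Step 9
Reactants: 19 methyl 4-[(1,4-dihydroxynaphthalen-2-yl)oxy]-1-hydroxy-3-(3-methylbut-2-enyl)-2-naphthoate
Product: 20 Rubioncolin C
Conditions: Ag2O (monovalent silver), Na2SO4, Et2O, rt
Reagents that add atoms: none
Why: Hydroquinone-to-quinone oxidation with a mild two-electron oxidant should act only on the 1,4-dihydroxynaphthalene ring, because the remaining naphthol is chelated to the ester, sits on an electron-poor ring and has no free para hydroxyl.

**Compound list**

1 | methyl 1,4-dihydroxy-2-naphthoate | COC(=O)c1cc(O)c2ccccc2c1O | starting material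
2 | methyl 3-bromo-1,4-dihydroxy-2-naphthoate | COC(=O)c1c(Br)c(O)c2ccccc2c1O | intermediate
3 | methyl 3-bromo-1,4-bis(trimethylsilyloxy)-2-naphthoate | COC(=O)c1c(Br)c(O[Si](C)(C)C)c2ccccc2c1O[Si](C)(C)C | intermediate
4 | methyl 3-lithio-1,4-bis(trimethylsilyloxy)-2-naphthoate (C3 aryllithium) | COC(=O)c1c([Li])c(O[Si](C)(C)C)c2ccccc2c1O[Si](C)(C)C | intermediate
5 | methyl 4-(lithiooxy)-3-(trimethylsilyl)-1-(trimethylsilyloxy)-2-naphthoate (lithium naphtholate) | COC(=O)c1c([Si](C)(C)C)c(O[Li])c2ccccc2c1O[Si](C)(C)C | intermediate
6 | methyl 4-(trifluoromethylsulfonyloxy)-3-(trimethylsilyl)-1-(trimethylsilyloxy)-2-naphthoate | COC(=O)c1c([Si](C)(C)C)c(OS(=O)(=O)C(F)(F)F)c2ccccc2c1O[Si](C)(C)C | intermediate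
7 | methyl 1-hydroxy-4-(trifluoromethylsulfonyloxy)-3-(trimethylsilyl)-2-naphthoate | COC(=O)c1c([Si](C)(C)C)c(OS(=O)(=O)C(F)(F)F)c2ccccc2c1O | intermediate
8 | methyl 1-(methoxymethoxy)-4-(trifluoromethylsulfonyloxy)-3-(trimethylsilyl)-2-naphthoate | COCOc1c(C(=O)OC)c([Si](C)(C)C)c(OS(=O)(=O)C(F)(F)F)c2ccccc12 | intermediate
9 | naphthalene-1,4-diol | Oc1ccc(O)c2ccccc12 | starting material
10 | 1,4-bis(methoxymethoxy)naphthalene | COCOc1ccc(OCOC)c2ccccc12 | intermediate
11 | [1,4-bis(methoxymethoxy)naphthalen-2-yl]lithium | COCOc1cc([Li])c(OCOC)c2ccccc12 | intermediate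
12 | lithium [1,4-bis(methoxymethoxy)naphthalen-2-yl]trimethoxyborate | COCOc1cc([B-](OC)(OC)OC)c(OCOC)c2ccccc12.[Li+] | intermediate
13 | 1,4-bis(methoxymethoxy)naphthalen-2-ol | COCOc1cc(O)c(OCOC)c2ccccc12 | intermediate
14 | prenyl bromide (1-bromo-3-methylbut-2-ene) | CC(C)=CCBr | starting material
15 | copper 1,4-bis(methoxymethoxy)naphthalen-2-olate (monovalent copper) | COCOc1cc(O[Cu])c(OCOC)c2ccccc12 | intermediate
16 | methyl 3,4-didehydro-1-(methoxymethoxy)-2-naphthoate (3,4-naphthalyne) | COCOC1=C(C(=O)OC)C#CC2=C1C=CC=C2 | intermediate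
17 | C3 arylcopper: methyl 4-{[1,4-bis(methoxymethoxy)naphthalen-2-yl]oxy}-3-cuprio-1-(methoxymethoxy)-2-naphthoate (monovalent copper) | COCOc1c(C(=O)OC)c([Cu])c(Oc3cc(OCOC)c4ccccc4c3OCOC)c2ccccc12 | intermediate
18 | methyl 4-{[1,4-bis(methoxymethoxy)naphthalen-2-yl]oxy}-1-(methoxymethoxy)-3-(3-methylbut-2-enyl)-2-naphthoate | COCOc1c(C(=O)OC)c(CC=C(C)C)c(Oc3cc(OCOC)c4ccccc4c3OCOC)c2ccccc12 | intermediate
19 | methyl 4-[(1,4-dihydroxynaphthalen-2-yl)oxy]-1-hydroxy-3-(3-methylbut-2-enyl)-2-naphthoate | COC(=O)c1c(CC=C(C)C)c(Oc2cc(O)c3ccccc3c2O)c2ccccc2c1O | intermediate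
20 | Rubioncolin C | COC(=O)c1c(CC=C(C)C)c(OC2=CC(=O)c3ccccc3C2=O)c2ccccc2c1O | target

**Step count**

Total: 9 steps. Longest linear sequence: 7 steps (steps 1–4, 7, 8, 9).

**Steps most likely to fail**

Step 7. The aryloxide oxygen may bond to C3 instead of C4, the C3 arylcopper may be protonated before it meets prenyl bromide, or allylation may take place at the tertiary terminus. The fallback drops the aryne and makes the two bonds separately by known chemistry; it sets out from 1 and comes back to the route at 20. Friedel–Crafts prenylation of 1 with 2-methylbut-3-en-2-ol and BF3·OEt2 in dioxane should give methyl 1,4-dihydroxy-3-(3-methylbut-2-enyl)-2-naphthoate F1. Acetylation of the unchelated O4 hydroxyl (Ac2O, pyridine, 0 °C) should give methyl 4-acetoxy-1-hydroxy-3-(3-methylbut-2-enyl)-2-naphthoate F2. Methoxymethylation of O1 (MOMCl, i-Pr2NEt, CH2Cl2) should give methyl 4-acetoxy-1-(methoxymethoxy)-3-(3-methylbut-2-enyl)-2-naphthoate F3. Methanolysis of the acetate (K2CO3, MeOH, 0 °C) should free methyl 4-hydroxy-1-(methoxymethoxy)-3-(3-methylbut-2-enyl)-2-naphthoate F4. Its phenoxide should displace bromide from 2-bromo-1,4-naphthoquinone by addition–elimination (K2CO3, DMF, rt) to give methyl 4-[(1,4-dioxo-1,4-dihydronaphthalen-2-yl)oxy]-1-(methoxymethoxy)-3-(3-methylbut-2-enyl)-2-naphthoate F5. O1 is protected before this coupling so that no free hydroquinone can exchange redox level with the bromoquinone. HCl in MeOH then removes the remaining methoxymethyl group and gives 20.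

Step 3. Addition of butyllithium or of the aryllithium to the methyl ester may compete with halogen–metal exchange and silyl migration. The fallback installs silicon by deprotonation with in-situ trapping, so that no aryllithium accumulates; it sets out from 1 and comes back at 8. Benzylation of the unchelated O4 hydroxyl (BnBr, K2CO3, acetone) should give methyl 4-(benzyloxy)-1-hydroxy-2-naphthoate F6. Methoxymethylation (NaH, MOMCl, DMF) should give methyl 4-(benzyloxy)-1-(methoxymethoxy)-2-naphthoate F7. Deprotonation of C3–H, flanked by the ester and the benzyloxy group, with LiTMP (lithium 2,2,6,6-tetramethylpiperidide) in the presence of TMSCl (THF, −78 °C) should give methyl 4-(benzyloxy)-1-(methoxymethoxy)-3-(trimethylsilyl)-2-naphthoate F8. Hydrogenolysis (H2, Pd/C, EtOAc) should free methyl 4-hydroxy-1-(methoxymethoxy)-3-(trimethylsilyl)-2-naphthoate F9. Triflation (Tf2O, pyridine, CH2Cl2, 0 °C) then gives 8.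

Step 1. Oxidation of the hydroquinone to the quinone may outrun ring bromination and leave a mixture of oxidation levels that the reductive wash does not fully resolve. The fallback separates the two events; it sets out from 1 and comes back at 2. Oxidation of 1 with Ag2O (monovalent silver) and MgSO4 in Et2O should give methyl 1,4-dioxo-1,4-dihydronaphthalene-2-carboxylate F10. Conjugate addition of HBr (33% in AcOH, CH2Cl2, 0 °C) at C3, which is β to both the C1 carbonyl and the ester, followed by enolisation, should then give 2.

**Further compounds**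

F1 | step 7 | methyl 1,4-dihydroxy-3-(3-methylbut-2-enyl)-2-naphthoate | COC(=O)c1c(CC=C(C)C)c(O)c2ccccc2c1O
F2 | step 7 | methyl 4-acetoxy-1-hydroxy-3-(3-methylbut-2-enyl)-2-naphthoate | COC(=O)c1c(CC=C(C)C)c(OC(C)=O)c2ccccc2c1O
F3 | step 7 | methyl 4-acetoxy-1-(methoxymethoxy)-3-(3-methylbut-2-enyl)-2-naphthoate | COCOc1c(C(=O)OC)c(CC=C(C)C)c(OC(C)=O)c2ccccc12
F4 | step 7 | methyl 4-hydroxy-1-(methoxymethoxy)-3-(3-methylbut-2-enyl)-2-naphthoate | COCOc1c(C(=O)OC)c(CC=C(C)C)c(O)c2ccccc12
F5 | step 7 | methyl 4-[(1,4-dioxo-1,4-dihydronaphthalen-2-yl)oxy]-1-(methoxymethoxy)-3-(3-methylbut-2-enyl)-2-naphthoate | COCOc1c(C(=O)OC)c(CC=C(C)C)c(OC3=CC(=O)c4ccccc4C3=O)c2ccccc12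
F6 | step 3 | methyl 4-(benzyloxy)-1-hydroxy-2-naphthoate | COC(=O)c1cc(OCc2ccccc2)c2ccccc2c1O
F7 | step 3 | methyl 4-(benzyloxy)-1-(methoxymethoxy)-2-naphthoate | COCOc1c(C(=O)OC)cc(OCc3ccccc3)c2ccccc12
F8 | step 3 | methyl 4-(benzyloxy)-1-(methoxymethoxy)-3-(trimethylsilyl)-2-naphthoate | COCOc1c(C(=O)OC)c([Si](C)(C)C)c(OCc3ccccc3)c2ccccc12
F9 | step 3 | methyl 4-hydroxy-1-(methoxymethoxy)-3-(trimethylsilyl)-2-naphthoate | COCOc1c(C(=O)OC)c([Si](C)(C)C)c(O)c2ccccc12
F10 | step 1 | methyl 1,4-dioxo-1,4-dihydronaphthalene-2-carboxylate | COC(=O)C1=CC(=O)c2ccccc2C1=O
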